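Ring A (the cyclohexene carrying the enolised β-keto ester) is closed last by joining C4, the ester-bearing carbon, to C5, the α-carbon of the ring B ketone. The target hides a 1,4-dicarbonyl (enolised C3 ketone and C6 ketone) across the ring A/B fusion, the retron of an oxidative enolate coupling. In one operation, Fe(acac)3 oxidation of the dianion of keto β-keto ester 23 should forge C4–C5, set C5 and deliver the enolised ring. The precursor, a lactone-fused cycloheptenone (rings B, C, D) bearing the C1 side chain, comes from a rhodium-carbenoid cyclopropanation/divinylcyclopropane Cope cascade that sets C11 and C14.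

Key step: step 15

Remark (numbering): cembrane-type locants are used for the polycyclic compounds: C1 = CH bearing isopropenyl, C2 = CH2, C3 = enol carbon, C4 = carbon bearing CO2Me, C5 = CH between C4 and the C6 ketone, C7 = CH, C8 = C(OH)CH3, C9 = CH2, C10 = O–CH, C11 = CH, C12=C13 = alkene, C14 = CH, C20 = lactone C=O. Ring A = C1–C5 + C14, ring B = C5–C7 + C11–C14, ring C = C7–C11, ring D = lactone.

Assumption: C5 and C7, both α to the C6 ketone and therefore epimerisable, are taken to settle in the cis-fused arrangement of the target (H5, H7, H11, H14 on one face).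

Step 1
Reactants: 1 methacrolein; 2 (triphenylphosphoranylidene)acetaldehyde
Product: 3 (2E)-4-methylpenta-2,4-dienal
Conditions: toluene, 80 °C, excess 1
Reagents that add atoms: none
Why: Wittig olefination with the stabilised formyl ylide should give the E-dienal, with excess enal suppressing double homologation.

Step 2
Reactants: 3 dienal; 4 1-methoxy-1-(trimethylsilyloxy)ethene
Product: 6 methyl (3R,4E)-3-hydroxy-6-methylhepta-4,6-dienoate, via trimethylsilyl ether 5 (not isolated)
Conditions: Ti(OiPr)4 (2 mol%), tridentate Schiff-base ligand from 2-amino-2'-hydroxy-1,1'-binaphthyl and 3-bromo-5-tert-butylsalicylaldehyde (antipode giving 3R), 3,5-di-tert-butylsalicylic acid, Et2O, 0 °C; then 1 M HCl, THF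
Reagents that add atoms: none
Why: Catalytic enantioselective Mukaiyama acetate aldol addition, in which the chiral tetravalent titanium complex shields one enal face and so sets the 3R carbinol (future C13–O).

Step 3
Reactants: 6 hydroxy ester
Product: 8 methyl (3E,5R)-6-methyl-5-(2-oxoethyl)hepta-3,6-dienoate, via allyl vinyl ether 7 (not isolated)
Conditions: butyl vinyl ether (excess), Pd(OCOCF3)2 (0.5 mol%), 4,7-diphenyl-1,10-phenanthroline, Et3N (cat.), 75 °C; then toluene, 130 °C, sealed tube
Reagents that add atoms: butyl vinyl ether C=COCCCC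
Why: Transfer vinylation followed by a [3,3] Claisen rearrangement through a chair with CH2CO2Me equatorial should transfer the 3R C–O chirality suprafacially to the new 5R centre (C1) and give the E-alkene.

Step 4
Reactants: 8 aldehyde ester
Product: 9 methyl (3E,5R)-5-(2,2-dimethoxyethyl)-6-methylhepta-3,6-dienoate
Conditions: HC(OMe)3, MeOH, PPTS (5 mol%), rt
Reagents that add atoms: trimethyl orthoformate COC(OC)OC; methanol CO
Why: Acid-catalysed acetalisation masks the future C3 aldehyde against the basic steps that follow.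

Step 5
Reactants: 9 acetal ester
Product: 10 (3E,5R)-5-(2,2-dimethoxyethyl)-6-methylhepta-3,6-dienoic acid
Conditions: LiOH·H2O, THF/H2O, 0 °C; cold 0.5 M HCl to pH 4
Reagents that add atoms: lithium hydroxide [Li+].[OH-]
Why: Mild saponification of the methyl ester, with a cold weakly acidic work-up that should leave the dimethyl acetal intact.

Step 6
Reactants: 11 (4R)-4-[(tert-butyldimethylsilyl)oxy]cyclopent-2-en-1-one
Product: 12 (4R)-4-[(tert-butyldimethylsilyl)oxy]-2-iodocyclopent-2-en-1-one
Conditions: I2, pyridine, CH2Cl2, 0 °C to rt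
Reagents that add atoms: iodine II
Why: α-Iodination of the enone by pyridine addition, iodination and elimination places the halogen on the future C7.

Step 7
Reactants: 12 iodoenone
Product: 13 (1S,4R)-4-[(tert-butyldimethylsilyl)oxy]-2-iodo-1-methylcyclopent-2-en-1-ol
Conditions: MeMgBr, CeCl3, THF, −78 °C
Reagents that add atoms: methylmagnesium bromide C[Mg]Br
Why: 1,2-Addition of the organocerium reagent anti to the bulky C4 silyloxy group should set the tertiary carbinol (C8) with OH cis to the C10 oxygen.

Step 8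
Reactants: 13 iodo alcohol
Product: 16 1-[(3R,5S)-3,5-dihydroxy-5-methylcyclopent-1-en-1-yl]ethan-1-one, via ethoxydiene 14 (not isolated), via silyl ether ketone 15 (not isolated)
Conditions: tributyl(1-ethoxyvinyl)stannane, Pd(PPh3)4 (5 mol%), CuI (10 mol%), CsF, DMF, 45 °C; then 48% aq. HF, MeCN, 0 °C to rt
Reagents that add atoms: tributyl(1-ethoxyvinyl)stannane CCCC[Sn](CCCC)(CCCC)C(=C)OCC; water O
Why: Stille coupling installs the masked acetyl group (C6, C5), and aqueous HF then hydrolyses the enol ether first and cleaves the silyl ether second.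

Step 9
Reactants: 16 diol enone; 10 acid
Product: 17 (1R,4S)-3-acetyl-4-hydroxy-4-methylcyclopent-2-en-1-yl (3E,5R)-5-(2,2-dimethoxyethyl)-6-methylhepta-3,6-dienoate
Conditions: EDC·HCl, DMAP (10 mol%), CH2Cl2, 0 °C
Reagents that add atoms: none
Why: Steglich esterification should acylate only the secondary allylic C10 hydroxyl, the tertiary C8 hydroxyl being too hindered.

Step 10
Reactants: 17 ester
Product: 18 (1R,4S)-3-acetyl-4-hydroxy-4-methylcyclopent-2-en-1-yl (3E,5R)-2-diazo-5-(2,2-dimethoxyethyl)-6-methylhepta-3,6-dienoate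
Conditions: p-ABSA, DBU, MeCN, 0 °C
Reagents that add atoms: 4-acetamidobenzenesulfonyl azide CC(=O)Nc1ccc(cc1)S(=O)(=O)N=[N+]=[N-]
Why: Regitz diazo transfer to the β,γ-unsaturated ester through its dienolate gives the vinyldiazoacetate with the E-alkene retained.

Step 11
Reactants: 18 vinyldiazoacetate
Product: 19 (1R,4S)-4-[(tert-butyldimethylsilyl)oxy]-3-{1-[(tert-butyldimethylsilyl)oxy]ethenyl}-4-methylcyclopent-2-en-1-yl (3E,5R)-2-diazo-5-(2,2-dimethoxyethyl)-6-methylhepta-3,6-dienoate
Conditions: TBSOTf (3 equiv), Et3N, CH2Cl2, −78 to 0 °C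
Reagents that add atoms: tert-butyldimethylsilyl trifluoromethanesulfonate CC(C)(C)[Si](C)(C)OS(=O)(=O)C(F)(F)F
Why: Soft enolisation of the methyl ketone gives the cross-conjugated 2-silyloxydiene and the same reagent silylates the tertiary alcohol.

Step 12
Reactants: 19 silyloxydiene vinyldiazoacetate
Product: 21 tricyclic silyl enol ether (rings B–C–D; C6=C7 and C12=C13; 1R,8S,10R,11R,14S), via cis-divinylcyclopropane 20 (not isolated)
Conditions: Rh2(OAc)4 (1 mol%), CH2Cl2, 40 °C, slow addition; then toluene, 80 °C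
Reagents that add atoms: none
Why: Tandem intramolecular cyclopropanation/Cope rearrangement (formal [4+3]) of a divalent rhodium vinylcarbenoid: the ester tether delivers C12 to the C11=C7 alkene on the face of the C10 oxygen (cis lactone, sets C11), the ring fusions force the two vinyl groups cis, and the boat Cope of the E-alkene places H14 cis to H11.

Step 13
Reactants: 21 tricyclic silyl enol ether
Product: 22 keto aldehyde (C6 ketone; C3 aldehyde; 8-OTBS; 1R,7R,8S,10R,11R,14S)
Conditions: 1 M HCl, THF, 0 °C
Reagents that add atoms: water O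
Why: Acid hydrolysis of the silyl enol ether and the dimethyl acetal, with protonation of C7 on the face opposite the C8 silyloxy group, should give the cis B/C fusion (also the expected thermodynamic epimer).

Step 14
Reactants: 22 keto aldehyde
Product: 23 keto β-keto ester (side chain C1–C2–C3(=O)–C4H2–CO2Me; 1R,7R,8S,10R,11R,14S)
Conditions: N2CHCO2Me, SnCl2 (20 mol%), CH2Cl2, rt
Reagents that add atoms: methyl diazoacetate COC(=O)C=[N+]=[N-]
Why: Roskamp homologation (addition of the diazo ester to the aldehyde, then 1,2-hydride shift with loss of N2) is selective for the aldehyde over the ring ketone.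

Step 15
Reactants: 23 keto β-keto ester
Product: 24 8-O-TBS ether of the target
Conditions: LiN(SiMe3)2 (2.3 equiv), THF, −78 °C; Fe(acac)3 (2.2 equiv), −78 to 0 °C
Reagents that add atoms: none
Why: Intramolecular oxidative enolate heterocoupling: two equivalents of base give the chelated β-keto ester enolate (C3=C4) and the kinetic C5=C6 ketone enolate (the methylene C5 is deprotonated, not the hindered methine C7), and trivalent iron oxidises the more electron-rich ketone enolate to an α-keto radical at C5. This radical is captured by C4 of the neighbouring β-keto ester enolate, and a second oxidation gives the 1,4-diketone, which tautomerises to the hydrogen-bonded enol of ring A; the closest known reaction type is the iron- or copper-mediated intramolecular coupling of a ketone enolate with a 1,3-dicarbonyl enolate. Ring A closes in a six-membered (enolendo) mode through bond C4–C5, the two carbons being held 1,6 by the C14–C1–C2–C3 chain. The new stereocentre C5 is controlled by C14: the tether reaches C5 only on the face carrying C1, which gives the cis A/B fusion, and C5 stays epimerisable toward that arrangement. The step needs C4–C5 coupling in preference to Michael addition of the β-keto ester to the C12=C13 alkylidene lactone and to homocoupling; low temperature, the lithium chelate and the six-membered intramolecular geometry should secure this.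

Step 16
Reactants: 24 silyl ether
Product: 25 target (1R,5S,7R,8S,10R,11R,14S)
Conditions: HF·pyridine, THF, 0 °C to rt
Reagents that add atoms: none
Why: Desilylation of the tertiary silyl ether with acidic fluoride avoids base-induced retro-aldol or dehydration of the β-hydroxy ketone.

Compound list
1 | methacrolein | C=C(C)C=O | starting material
2 | (triphenylphosphoranylidene)acetaldehyde | O=CC=P(c1ccccc1)(c1ccccc1)c1ccccc1 | starting material
3 | (2E)-4-methylpenta-2,4-dienal | C=C(C)/C=C/C=O | intermediate
4 | 1-methoxy-1-(trimethylsilyloxy)ethene | C=C(OC)O[Si](C)(C)C | starting material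
5 | methyl (3R,4E)-6-methyl-3-(trimethylsilyloxy)hepta-4,6-dienoate | COC(=O)C[C@@H](O[Si](C)(C)C)/C=C/C(C)=C | intermediate
6 | methyl (3R,4E)-3-hydroxy-6-methylhepta-4,6-dienoate | COC(=O)C[C@@H](O)/C=C/C(C)=C | intermediate
7 | methyl (3R,4E)-3-(ethenyloxy)-6-methylhepta-4,6-dienoate | COC(=O)C[C@@H](OC=C)/C=C/C(C)=C | intermediate
8 | methyl (3E,5R)-6-methyl-5-(2-oxoethyl)hepta-3,6-dienoate | COC(=O)C/C=C/[C@@H](CC=O)C(C)=C | intermediate
9 | methyl (3E,5R)-5-(2,2-dimethoxyethyl)-6-methylhepta-3,6-dienoate | COC(=O)C/C=C/[C@@H](CC(OC)OC)C(C)=C | intermediate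
10 | (3E,5R)-5-(2,2-dimethoxyethyl)-6-methylhepta-3,6-dienoic acid | OC(=O)C/C=C/[C@@H](CC(OC)OC)C(C)=C | intermediate
11 | (4R)-4-[(tert-butyldimethylsilyl)oxy]cyclopent-2-en-1-one | O=C1C[C@@H](O[Si](C)(C)C(C)(C)C)C=C1 | starting material
12 | (4R)-4-[(tert-butyldimethylsilyl)oxy]-2-iodocyclopent-2-en-1-one | O=C1C[C@@H](O[Si](C)(C)C(C)(C)C)C=C1I | intermediate
13 | (1S,4R)-4-[(tert-butyldimethylsilyl)oxy]-2-iodo-1-methylcyclopent-2-en-1-ol | C[C@]1(O)C[C@@H](O[Si](C)(C)C(C)(C)C)C=C1I | intermediate
14 | (1S,4R)-4-[(tert-butyldimethylsilyl)oxy]-2-(1-ethoxyethenyl)-1-methylcyclopent-2-en-1-ol | C=C(OCC)C1=C[C@H](O[Si](C)(C)C(C)(C)C)C[C@]1(C)O | intermediate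
15 | 1-[(3R,5S)-3-[(tert-butyldimethylsilyl)oxy]-5-hydroxy-5-methylcyclopent-1-en-1-yl]ethan-1-one | CC(=O)C1=C[C@H](O[Si](C)(C)C(C)(C)C)C[C@]1(C)O | intermediate
16 | 1-[(3R,5S)-3,5-dihydroxy-5-methylcyclopent-1-en-1-yl]ethan-1-one | CC(=O)C1=C[C@H](O)C[C@]1(C)O | intermediate
17 | (1R,4S)-3-acetyl-4-hydroxy-4-methylcyclopent-2-en-1-yl (3E,5R)-5-(2,2-dimethoxyethyl)-6-methylhepta-3,6-dienoate | CC(=O)C1=C[C@H](OC(=O)C/C=C/[C@@H](CC(OC)OC)C(C)=C)C[C@]1(C)O | intermediate
18 | (1R,4S)-3-acetyl-4-hydroxy-4-methylcyclopent-2-en-1-yl (3E,5R)-2-diazo-5-(2,2-dimethoxyethyl)-6-methylhepta-3,6-dienoate | CC(=O)C1=C[C@H](OC(=O)C(=[N+]=[N-])/C=C/[C@@H](CC(OC)OC)C(C)=C)C[C@]1(C)O | intermediate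
19 | bis-silylated vinyldiazoacetate (8-OTBS; C6 silyl dienol ether) | C=C(O[Si](C)(C)C(C)(C)C)C1=C[C@H](OC(=O)C(=[N+]=[N-])/C=C/[C@@H](CC(OC)OC)C(C)=C)C[C@]1(C)O[Si](C)(C)C(C)(C)C | intermediate
20 | cis-divinylcyclopropane lactone (cyclopropane C7–C11–C12 fused to rings C and D) | C=C(O[Si](C)(C)C(C)(C)C)[C@]12[C@]3(/C=C/[C@@H](CC(OC)OC)C(C)=C)C(=O)O[C@H](C[C@]1(C)O[Si](C)(C)C(C)(C)C)[C@H]23 | intermediate
21 | tricyclic silyl enol ether, rings B–C–D (C6-OTBS, C6=C7, C12=C13, 8-OTBS, acetal side chain on C14; 1R,8S,10R,11R,14S) | C=C(C)[C@H](CC(OC)OC)[C@H]1CC(O[Si](C)(C)C(C)(C)C)=C2[C@@H]3C(=C1)C(=O)O[C@@H]3C[C@]2(C)O[Si](C)(C)C(C)(C)C | intermediate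
22 | keto aldehyde (C6 ketone, C3 aldehyde, 8-OTBS; 1R,7R,8S,10R,11R,14S) | C=C(C)[C@H](CC=O)[C@H]1CC(=O)[C@@H]2[C@@H]3C(=C1)C(=O)O[C@@H]3C[C@]2(C)O[Si](C)(C)C(C)(C)C | intermediate
23 | keto β-keto ester (1R,7R,8S,10R,11R,14S) | C=C(C)[C@H](CC(=O)CC(=O)OC)[C@H]1CC(=O)[C@@H]2[C@@H]3C(=C1)C(=O)O[C@@H]3C[C@]2(C)O[Si](C)(C)C(C)(C)C | intermediate
24 | 8-O-tert-butyldimethylsilyl ether of the target | C=C(C)[C@@H]1CC(O)=C(C(=O)OC)[C@H]2C(=O)[C@@H]3[C@@H]4C(=C[C@H]21)C(=O)O[C@@H]4C[C@]3(C)O[Si](C)(C)C(C)(C)C | intermediate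
25 | target, tetracyclic enol β-keto ester lactone (1R,5S,7R,8S,10R,11R,14S) | C=C(C)[C@@H]1CC(O)=C(C(=O)OC)[C@H]2C(=O)[C@@H]3[C@@H]4C(=C[C@H]21)C(=O)O[C@@H]4C[C@]3(C)O | target

Total step count: 16. Longest linear sequence: 13 steps (steps 1–5 and 9–16, from methacrolein); the cyclopentene branch is steps 6–8.

Steps most likely to fail

Step 15 (key step). The β-keto ester enolate may add in Michael fashion to the C12=C13 alkylidene lactone, or the second deprotonation may stray to C7 or C2, before the oxidant acts. The fallback sets out from 23 and avoids a long-lived free dianion. In-situ trapping with LiN(SiMe3)2/Me3SiCl (THF, −78 °C) should give the isolable bis(trimethylsilyl enol ether) F1 (C3=C4 and C5=C6 enol ethers). Single-electron oxidation with (NH4)2Ce(NO3)6/NaHCO3 in MeCN at −20 °C should then couple C4 with C5 through the enol ether radical cation and, after loss of both silyl groups, come back to the route at 24.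

Step 12. The rhodium carbenoid may be diverted (attack at the electron-rich enol ether terminus, C–H insertion, pyrazole formation from the vinyl diazo ester), or cyclopropanation of the hindered trisubstituted C11=C7 alkene may be too slow. The fallback sets out from 17 and builds the same cyclopropane without a carbene. LiN(SiMe3)2 (THF, −78 to 0 °C) should trigger 5-exo Michael addition of the ester dienolate (C12) to the enone carbon C11, giving the cis-fused keto lactone F2. Excess LiN(SiMe3)2 followed by I2 should close the C7–C12 bond by oxidative 1,3-coupling of the bis-enolate, giving the vinylcyclopropyl methyl ketone F3. TBSOTf/Et3N converts F3 into the divinylcyclopropane 20, which undergoes the Cope rearrangement and comes back to the route at 21.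

Step 14. Lewis-acid activation of the aldehyde may trigger carbonyl-ene closure onto the neighbouring isopropenyl group or aldol reaction with the ring ketone instead of the homologation. The fallback sets out from 22 and changes the oxidation level. Pinnick oxidation (NaClO2, NaH2PO4, 2-methyl-2-butene) gives the carboxylic acid F4. Acylation of Meldrum's acid (DCC, DMAP, CH2Cl2) gives the acyl Meldrum's acid F5, and methanolysis in refluxing MeOH comes back to the route at 23.

Further compounds
F1 | step 15 | bis(trimethylsilyl enol ether) of 23 (C3-OTMS=C4 and C5=C6-OTMS) | C=C(C)[C@H](CC(O[Si](C)(C)C)=CC(=O)OC)[C@H]1C=C(O[Si](C)(C)C)[C@@H]2[C@@H]3C(=C1)C(=O)O[C@@H]3C[C@]2(C)O[Si](C)(C)C(C)(C)C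
F2 | step 12 | cis-fused keto lactone from Michael addition (C11–C12 bond; C7 and C12 epimers) | CC(=O)C1[C@@H]2C(/C=C/[C@@H](CC(OC)OC)C(C)=C)C(=O)O[C@@H]2C[C@]1(C)O
F3 | step 12 | vinylcyclopropyl methyl ketone (cyclopropane C7–C11–C12; free 8-OH) | CC(=O)[C@]12[C@]3(/C=C/[C@@H](CC(OC)OC)C(C)=C)C(=O)O[C@H](C[C@]1(C)O)[C@H]23
F4 | step 14 | carboxylic acid from 22 (C3 acid) | C=C(C)[C@H](CC(=O)O)[C@H]1CC(=O)[C@@H]2[C@@H]3C(=C1)C(=O)O[C@@H]3C[C@]2(C)O[Si](C)(C)C(C)(C)C
F5 | step 14 | acyl Meldrum's acid of F4 | C=C(C)[C@H](CC(=O)C4C(=O)OC(C)(C)OC4=O)[C@H]1CC(=O)[C@@H]2[C@@H]3C(=C1)C(=O)O[C@@H]3C[C@]2(C)O[Si](C)(C)C(C)(C)C
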